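The readings are calculated from invented constants, and the scatter is random.

Target does not keep. Once formed, a target molecule can turn into over-reaction product at any moment, so its fate depends on how long it has stood.

| flask | substrate | coupling partner | temperature | remark | time |
|---|---|---|---|---|---|
| delta | 2 M | 0.45 equiv | −15 °C | run made earlier |  |
| beta | 2 M | 0.45 equiv | 15 °C | run made earlier |  |
| ash | 2.0 M | 0.900 equiv | 40 °C |  | 4.0 h |
| maple | 2.0 M | 0.900 equiv | −10 °C |  | 4.0 h |
| cedar | 2.0 M | 0.900 equiv | 15 °C |  | 4.0 h |

| run | time / h | target / % | over-reaction product / % | substrate / % |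
|---|---|---|---|---|
| delta | 4.00 | 13.9 | 0.2 | 84.8 |
| delta | 10.0 | 25.5 | 0.1 | 72.9 |
| delta | 20.0 | 33.9 | 0.6 | 63.2 |
| delta | 50.0 | 40.6 | 1.7 | 52.4 |
| beta | 0.833 | 25.6 | 1.6 | 66.7 |
| beta | 2.50 | 34.1 | 4.3 | 47.9 |
| beta | 5.00 | 31.9 | 10.8 | 37.1 |
| beta | 10.0 | 23.8 | 20.8 | 28.9 |

(standard deviation of a reading: 0.3 percentage points)

- the earlier runs were read with a standard deviation of 0.3 percentage points

1. which flask leads in share of target in all that became target or over-reaction product ("all alike" within 1.5 percentage points) (ash / maple / cedar / all alike)
2. share of target in all that became target or over-reaction product, ash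
3. share of target in all that became target or over-reaction product, maple
4. share of target in all that became target or over-reaction product, cedar

Take that step as first order with constant k. A molecule that has stood for a time survives with chance exp(−k × time), and the asked share, the selectivity for target, is that chance averaged over the molecules.

The beta run, at the temperature of cedar, gives k. Between 5.00 h and 10.0 h the over-reaction product of the beta run gains 10 points, from a mean target of 27.9 %, so k reads 0.0718 h⁻¹.

The shares of the beta run then give ages: 1.65 h at 2.50 h and 4.06 h at 5.00 h. Interpolation in the beta run to 4.0 h gives 3.10 h, the mean age of target: the time that makes exp(−k × time) equal the share. It lies between 2.00 h for evenly spread births and 4.0 h for births at the start. Cedar borrows this age, although the beta run held less coupling partner, and gets 80.1 %.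

The delta run adds 1.1 points of over-reaction product over its last interval, so k reads 9.84 × 10⁻⁴ h⁻¹ at −15 °C, and Arrhenius gives a slope of 10600 K. Maple, taken with evenly spread births, reaches 99.6 %. Ash, with the borrowed age, falls to 1.44 %. In this reckoning maple leads.

The weak link is that gain, read with a scatter of 0.3 points. Dividing the final 1.7 % of the delta run by the whole area under its target curve gives 0.00109 h⁻¹ and a slope of 10400 K. The reckoning then puts maple at 99.5 % and ash at 1.92 %.

The forecast names maple, with 99.4 % for maple, 80 % for cedar and 2.5 % for ash, where “target forms quickly and then nearly all decays”. Its ash figure stands above the reckoning here.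

The flasks give 99.5 % for maple, 80.0 % for cedar and 1.29 % for ash, so maple leads.

    substrate + coupling partner → target, rate k1*[substrate]^1.5*[coupling partner] (k = 8.90 × 10⁻⁴ M⁻¹·⁵ s⁻¹, Ea = 54.0 kJ mol⁻¹)
    2 substrate → self-condensation product A (k = 1.50 × 10⁻⁴ M⁻¹ s⁻¹, Ea = 84.0 kJ mol⁻¹)
    2 substrate → self-condensation product B (k = 6.40 × 10⁻⁷ M⁻¹ s⁻¹, Ea = 75.0 kJ mol⁻¹)
    target → over-reaction product (k = 4.00 × 10⁻⁴ s⁻¹, Ea = 90.0 kJ mol⁻¹)
    (constants at 40 °C)

At 4.00 h cedar makes target at 0.693 times the rate at which it uses target up, each step taken net. The same flask as cedar with 0.50 M of substrate ends at a share of 84.3 %, which through the same 0.0718 h⁻¹ means a mean age of 2.38 h, shorter than the 3.10 h borrowed from the beta run for cedar.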